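At 10 °C, with 0.71 mol% of Kat and 0.076 mol% of Kat2, the north-west flask makes Prd along a nearly straight line while its Sbt falls. On the candidate steps, Oth passes into solution as Ptn, Kat joins Ptn to Sbt to give Prd and to Sbt2 to give Prd2, and Kat2 interconverts Sbt and Sbt2.

common to all: Sbt 0.016 M; Sbt2 0.016 M; Oth 0.98 mM (held)

| run | Kat | Kat2 | temperature | remark | time |
|---|---|---|---|---|---|
| south-east | 0.072 mol% | 0.076 mol% | −5 °C | run made earlier |  |
| north-west | 0.71 mol% | 0.076 mol% | 10 °C | run made earlier |  |
| south | 0.27 mol% | 0.14 mol% | −5 °C | run made earlier |  |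
| ash | 0.2 mol% | 0.076 mol% | 20 °C |  | 20 h |
| oak | 0.08 mol% | 0.076 mol% | 20 °C |  | 20 h |
| cedar | 0.08 mol% | 0.3 mol% | 0 °C |  | 20 h |
| larch | 0.27 mol% | 0.076 mol% | 20 °C |  | 20 h |
| alder | 0.8 mol% | 0.076 mol% | 5 °C |  | 20 h |

| run | time / h | Prd / % | Sbt / % |
|---|---|---|---|
| south-east | 3.00 | 0 | 50 |
| south-east | 6.00 | 0 | 45 |
| south-east | 15.0 | 5 | 49 |
| south-east | 20.0 | 6 | 45 |
| south-east | 30.0 | 10 | 41 |
| south-east | 40.0 | 12 | 45 |
| south-east | 48.0 | 12 | 40 |
| north-west | 1.50 | 4 | 46 |
| north-west | 2.50 | 6 | 43 |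
| north-west | 4.00 | 11 | 44 |
| north-west | 6.00 | 15 | 39 |
| north-west | 10.0 | 22 | 35 |
| north-west | 15.0 | 35 | 27 |
| north-west | 25.0 | 53 | 15 |
| south | 10.0 | 7 | 42 |
| south | 20.0 | 18 | 38 |
| south | 30.0 | 26 | 31 |
| south | 40.0 | 31 | 28 |
| south | 48.0 | 37 | 25 |

(scatter of a reading: 1.5 percentage points)

- Kat is single-handed; Sbt and Sbt2 are mirror images of each other, charged as a racemate, each of them at the stated concentration
- at the start none of Ptn is dissolved
- the analysis behind the earlier runs scatters by 1.5 percentage points, standard deviation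
- candidate steps: Sbt + Kat2 <-> Sbt2 + Kat2; Ptn + Kat + Sbt -> Kat + Prd; Oth <-> Ptn; Ptn + Kat + Sbt2 -> Kat + Prd2

- ranking by amount of Prd, in percent of the Sbt and Sbt2 together charged, from high to low, at 20 h (ash / oak / cedar / larch / alder)
- the amount of Prd, in percent of the Sbt and Sbt2 together charged of the flask you put first, at 20 h
- the amount of Prd, in percent of the Sbt and Sbt2 together charged of the flask you put last, at 20 h

The decision is which charge to run if Prd at 20 h is what counts. In the north-west run, Sbt falls from 46% to 15% between 1.50 h and 25.0 h, a factor of 3.07. Over the same run the Prd slope read from the first four readings is 0.0244 h⁻¹ and from the last three 0.0207 h⁻¹, a factor of 1.18. The slope falls by a smaller factor than Sbt, so these readings of the north-west run look close to apparent zero order in Sbt, and the slope is frozen here. Let v be the steady Prd slope of the north-west run, as a fraction of the Sbt and Sbt2 together charged per hour, taken from its first reading to its last: 0.0209 h⁻¹.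

Alder holds 0.8 mol% of Kat against north-west's 0.71 mol% and runs colder, at 5 °C. My own reckoning keeps v unchanged for alder, which gives 41.8% Prd at 20 h. It gives no figure for larch, which carries a third of alder's Kat at 20 °C, above the 10 °C of the north-west run. Alder is therefore the charge this reckoning would run, as a judgement: its Kat and temperature stand close to those of a run that showed v.

The forecast differs: larch > ash > alder > oak > cedar, with 47% first and 11% last, from “Combining catalyst and transfer resistances in series”. Its larch figure asks for a mean slope of 0.0235 h⁻¹, steeper than v, and on this point the two part.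

The flasks give alder > larch > ash > oak > cedar, with 40.5% first and 8.70% last.

    Sbt + Kat2 ⇌ Sbt2 + Kat2, rate k1*[Kat2]*[Sbt] forward; the back reaction follows from the equilibrium constant (k = 49.0 L mol⁻¹ s⁻¹, Ea = 50.0 kJ mol⁻¹)
    Ptn + Kat + Sbt → Kat + Prd (k = 690 L² mol⁻² s⁻¹, Ea = 35.0 kJ mol⁻¹)
    Oth ⇌ Ptn, rate k3*(csat - [Ptn]) (kL = 4.40 × 10⁻⁴ s⁻¹)
    Ptn + Kat + Sbt2 → Kat + Prd2 (k = 250 L² mol⁻² s⁻¹, Ea = 36.0 kJ mol⁻¹)
    (constants at 20 °C)

Alder lands 1.3 percentage points below the frozen-slope figure, and larch, at 36.1%, stays under v times 20 h. The neighbour is the alder charge read at 12 h. There v gives 25.1%, and the flask holds 25.8% Prd beside 9.36% Prd2, with Sbt2 the largest share of the Sbt and Sbt2 together charged at 32.9%.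

The data come from a simulation for substances that don't exist.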